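The constants are made up; the result is computed.

Which flask still holds its product as target when the run ends, rather than as side product or isomer of the product?

all flasks: starting material 2.1 M; partner 1.00 equiv; time 20 min

|  | temperature |
|---|---|
| grey | 30 °C |
| amber | 90 °C |
| red | 70 °C |
| teal | 50 °C |

- the flask with the highest share of target in all that became target or side product or isomer of the product ("all alike" if they lie within 1.5 percentage points) (grey / amber / red / teal / all alike)
- share of target in all that became target or side product or isomer of the product, grey
- share of target in all that became target or side product or isomer of the product, amber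
- share of target in all that became target or side product or isomer of the product, red
- share of target in all that became target or side product or isomer of the product, teal

- constants are those at 50 °C; use the activation energies and enthalpies for any other temperature

    starting material + partner → intermediate A (k1 = 6.54 × 10⁻⁴ M⁻¹ s⁻¹, Ea1 = 85.0 kJ mol⁻¹)
    intermediate A ⇌ intermediate B (K2 = 20, k2 = 0.00179 s⁻¹, Ea2 = 100 kJ mol⁻¹, ΔH2 = −46.0 kJ mol⁻¹)
    starting material + partner → intermediate C (k3 = 1.74 × 10⁻⁴ M⁻¹ s⁻¹, Ea3 = 68.0 kJ mol⁻¹)
    intermediate B → target (k4 = 5.97 × 10⁻⁴ s⁻¹, Ea4 = 94.0 kJ mol⁻¹)
    intermediate C ⇌ intermediate D (K5 = 1.19, k5 = 0.00102 s⁻¹, Ea5 = 91.0 kJ mol⁻¹, ΔH5 = −33.0 kJ mol⁻¹)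
    intermediate C → side product (k6 = 5.24 × 10⁻⁵ s⁻¹, Ea6 = 97.0 kJ mol⁻¹)
    target ⇌ isomer of the product (K7 = 1.5, k7 = 1.98 × 10⁻⁴ s⁻¹, Ea7 = 112 kJ mol⁻¹, ΔH7 = −20.0 kJ mol⁻¹)
    (constants at 50 °C)

Target, once made, turns reversibly into isomer of the product, with forward constant 1.98 × 10⁻⁴ s⁻¹ and equilibrium constant 1.5 at 50 °C. The teal flask runs at that temperature, so it needs no rescaling. The step is first order both ways, so it integrates in closed form. Forward and back constants added give a half-life of 35.0 min for the gap to equilibrium, which I call the pair half-life. At equilibrium in the teal flask, target would be 40.0% of the pair.

In the teal flask the pair half-life is longer than the run of 20 min. Even target present from the first moment would have lost 19.6% of the pair by then, and real target arrives later through the intermediates. So I commit to isomer below that fraction in the teal flask, which is kinetic control of the pair. In the red flask the pair half-life is 2.53 min, shorter than the run, so that flask passes through 7.91 of its own half-lives and I expect its pair close to equilibrium, which is thermodynamic control. I therefore put teal above red, whose pair half-life is shorter than that of teal. Grey and amber I leave open: this clock speaks of isomer, and side product comes by a separate branch.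

The forecast names teal, with grey at 65.4%, amber at 53.8%, red at 51.4% and teal at 89.1%, and says of teal: “Isomerisation is only partly complete”.

The simulation gives teal as the highest, with grey at 65.3%, amber at 53.8%, red at 52.1% and teal at 89.3%.

In the teal flask, isomer stands at 0.741% of the charge against 9.75% target, so it is 7.06% of the pair, less than my bound of 19.6%. Left for 200 min, the teal flask passes through 5.71 pair half-lives, which shrinks a gap present at the start to 1.90% of itself. There it reads 33.6% target and 40.5% isomer, so target is 45.3% of the pair, still above 40.0%, and the asked share has fallen to 42.6%.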